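**Retrosynthetic overview**

1. The strategy rests on ring B of the cis-decalin, the cyclohexenone C5–C6=C7–C8(=O)–C9–C10. Cutting its fusion bond C5–C10 and the C8–C9 bond opens both rings to one acyclic triene: a C5=C6–C7=C8–OSi dienol ether and a C9=C10 Z-enoate, joined by C1–C4, which carry the C3–O and C4–methyl stereocentres.
2. Rings A and B form together in one intramolecular Diels–Alder step (ring B by the cycloaddition, ring A through the tether). Afterwards C8–O becomes the ketone, the C9 ester is excised, C7 is iodinated and coupled with the C11 propanoate, and C3–OH is angeloylated last.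
3. The triene comes from dienol silylation of an E-enal. The enal comes from hydroboration, oxidation and formyl-Wittig homologation of the isopropenyl group, which an anti-selective asymmetric 2-methylcrotylboration of methyl (Z)-6-oxohex-2-enoate installs together with C3 and C4.
4. That aldehyde comes from pent-4-enal by Z-selective olefination and selective ozonolysis.

Key step: step 10

Remark: bicyclic compounds carry eremophilane numbering (ring A = C1–C5 and C10, ring B = C5–C10; β is the face of the C5 methyl; "octal-6-ene" means the C6=C7 octalin); (E)-2-bromobut-2-ene is taken as commercial, and the ligand antipode in step 15 is the one that gives 11R in a model coupling of 2-iodo-4,4-dimethylcyclohex-2-enone.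

**Route**

Step 1
Reactants: 1 pent-4-enal; 2 methyl bis(2,2,2-trifluoroethyl)phosphonoacetate
Product: 3 methyl (2Z)-hepta-2,6-dienoate
Conditions: KN(SiMe3)2, 18-crown-6, THF, −78 °C
Reagents that add atoms: none
Why: Still–Gennari olefination; with the electron-poor trifluoroethyl phosphonate the adduct collapses faster than it equilibrates, so the kinetic Z-enoate should result.

Step 2
Reactants: 3 methyl (2Z)-hepta-2,6-dienoate
Product: 5 methyl (2Z)-6-oxohex-2-enoate, via secondary ozonide 4 (not isolated)
Conditions: O3 (to the Sudan Red 7B end point), CH2Cl2, −78 °C; then PPh3, −78 °C → rt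
Reagents that add atoms: ozone, [O-][O+]=O
Why: Ozonolysis with reductive work-up; electrophilic ozone attacks the isolated monosubstituted alkene much faster than the conjugated, electron-poor enoate, so titration to the dye end point should leave the Z-enoate intact.

Step 3
Reactants: 6 (E)-2-bromobut-2-ene; 7 2-(chloromethyl)-4,4,5,5-tetramethyl-1,3,2-dioxaborolane
Product: 10 4,4,5,5-tetramethyl-2-[(2E)-2-methylbut-2-en-1-yl]-1,3,2-dioxaborolane, via alkenyllithium 8 (not isolated), via boronate complex 9 (not isolated)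
Conditions: t-BuLi (2 equiv), Et2O, −78 °C; then 7, −78 °C → rt
Reagents that add atoms: none
Why: Bromine–lithium exchange with retention followed by Matteson homologation (1,2-shift of the alkenyl group from boron to the chloromethyl carbon) should give the allylboronate with the alkene geometry unchanged, which the anti selectivity of step 4 depends on.

Step 4
Reactants: 5 methyl (2Z)-6-oxohex-2-enoate; 10 4,4,5,5-tetramethyl-2-[(2E)-2-methylbut-2-en-1-yl]-1,3,2-dioxaborolane
Product: 12 methyl (2Z,6S,7R)-6-hydroxy-7,8-dimethylnona-2,8-dienoate, via pinacol borate 11 (not isolated)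
Conditions: (R)-TRIP [(R)-3,3′-bis(2,4,6-triisopropylphenyl)-1,1′-binaphthyl-2,2′-diyl hydrogen phosphate] (5 mol%), 4 Å MS, PhMe, −30 °C; aq. NaHCO3
Reagents that add atoms: none
Why: Chiral-phosphoric-acid-catalysed allylboration through a closed chair transition state: the E-configured γ-methyl sits equatorial and gives the anti C6/C7 pair, and the (R)-acid, bound to a boronate oxygen and the formyl hydrogen, is expected to expose the Re face of the aldehyde, which gives 6S (eremophilane C3 and C4).

Step 5
Reactants: 12 methyl (2Z,6S,7R)-6-hydroxy-7,8-dimethylnona-2,8-dienoate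
Product: 13 methyl (2Z,6S,7R)-6-[(tert-butyldimethylsilyl)oxy]-7,8-dimethylnona-2,8-dienoate
Conditions: TBSOTf, 2,6-lutidine, CH2Cl2, −78 → 0 °C
Reagents that add atoms: tert-butyldimethylsilyl trifluoromethanesulfonate, CC(C)(C)[Si](C)(C)OS(=O)(=O)C(F)(F)F
Why: Silyl triflate with a hindered base silylates the hindered secondary alcohol without touching the ester or the alkenes; no stereocentre is affected.

Step 6
Reactants: 13 methyl (2Z,6S,7R)-6-[(tert-butyldimethylsilyl)oxy]-7,8-dimethylnona-2,8-dienoate
Product: 15 methyl (2Z,6S,7R)-6-[(tert-butyldimethylsilyl)oxy]-9-hydroxy-7,8-dimethylnon-2-enoate (C8 epimers), via alkylborane 14 (not isolated)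
Conditions: 9-BBN, THF, 0 °C → rt; then NaBO3·4H2O, H2O, rt
Reagents that add atoms: sodium perborate, B(=O)O[O-].[Na+]
Why: Anti-Markovnikov hydroboration–oxidation; 9-BBN adds to the 1,1-disubstituted alkene far faster than to the conjugated ester and perborate oxidises the C–B bond without attacking the enoate; the uncontrolled C8 centre is destroyed in step 9.

Step 7
Reactants: 15 methyl (2Z,6S,7R)-6-[(tert-butyldimethylsilyl)oxy]-9-hydroxy-7,8-dimethylnon-2-enoate
Product: 16 methyl (2Z,6S,7R)-6-[(tert-butyldimethylsilyl)oxy]-7,8-dimethyl-9-oxonon-2-enoate (C8 epimers)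
Conditions: Dess–Martin periodinane, CH2Cl2, 0 °C → rt
Reagents that add atoms: none
Why: Dess–Martin oxidation of the primary alcohol to the aldehyde under near-neutral conditions; the adjacent C8 centre need not be preserved.

Step 8
Reactants: 16 methyl (2Z,6S,7R)-6-[(tert-butyldimethylsilyl)oxy]-7,8-dimethyl-9-oxonon-2-enoate; 17 (triphenylphosphoranylidene)acetaldehyde
Product: 18 methyl (2Z,6S,7R,9E)-6-[(tert-butyldimethylsilyl)oxy]-7,8-dimethyl-11-oxoundeca-2,9-dienoate (C8 epimers)
Conditions: PhMe, 80 °C
Reagents that add atoms: none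
Why: Wittig olefination with the stabilised formyl ylide should give the E-enal, and the α-branch of the aldehyde disfavours a second homologation.

Step 9
Reactants: 18 methyl (2Z,6S,7R,9E)-6-[(tert-butyldimethylsilyl)oxy]-7,8-dimethyl-11-oxoundeca-2,9-dienoate
Product: 19 methyl (2Z,6S,7R,8E,10E)-6-[(tert-butyldimethylsilyl)oxy]-7,8-dimethyl-11-[(triisopropylsilyl)oxy]undeca-2,8,10-trienoate
Conditions: TIPSOTf, Et3N, CH2Cl2, −78 → 0 °C; filtration through Et3N-deactivated silica, used at once
Reagents that add atoms: triisopropylsilyl trifluoromethanesulfonate, CC(C)[Si](C(C)C)(C(C)C)OS(=O)(=O)C(F)(F)F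
Why: Vinylogous enol silylation: the triflate O-silylates the enal and Et3N removes the γ-hydrogen (eremophilane C5–H); the s-trans E-enal fixes the 10E enol ether, and the branched substituent should go trans to C7 (8E) to avoid allylic strain, with the other C5=C6 isomer expected as a minor component.

Step 10
Reactants: 19 methyl (2Z,6S,7R,8E,10E)-6-[(tert-butyldimethylsilyl)oxy]-7,8-dimethyl-11-[(triisopropylsilyl)oxy]undeca-2,8,10-trienoate
Product: 20 methyl 3β-[(tert-butyldimethylsilyl)oxy]-4β,5β-dimethyl-8α-[(triisopropylsilyl)oxy]-10βH-octal-6-ene-9α-carboxylate (cis-fused)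
Conditions: degassed PhMe (0.01 M), BHT (5 mol%), 160 °C, sealed tube
Reagents that add atoms: none
Why: Thermal, concerted but asynchronous [4+2] cycloaddition (type 1 intramolecular Diels–Alder reaction of a 1,7,9-decatrienoate, a known reaction class), in which the nucleophilic diene terminus C5 of the 1-silyloxydiene bonds to the enoate β-carbon C10 and C8 bonds to C9, the polarity-matched orientation. Ring B closes as the new cyclohexene by the cycloaddition itself, and ring A closes in the same event as a six-membered carbocycle through the C1–C4 tether when C5–C10 forms. C9 and C10 keep the cis relation of ester and tether of the Z-dienophile, and C8 follows from the E-enol ether in the ester-endo transition state (8-OTIPS cis to 9-CO2Me). The C5/C10 fusion should be cis because for a Z-dienophile the endo ester carries the tether endo as well. The configuration of C5 and C10 relative to C4 is set by a chair-like tether with the C3 silyloxy group equatorial and the C4 methyl axial (away from the in-plane C5 methyl), so that C6 is axial and C9 equatorial on the forming ring A, whereas the other cis-fused approach would put C9 syn-axial to the C4 methyl. The step needs endo selectivity and this facial selectivity; C8 and C9 are erased later, so isomers at those two centres converge.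

Step 11
Reactants: 20 methyl 3β-[(tert-butyldimethylsilyl)oxy]-4β,5β-dimethyl-8α-[(triisopropylsilyl)oxy]-10βH-octal-6-ene-9α-carboxylate
Product: 21 methyl 3β,8α-dihydroxy-4β,5β-dimethyl-10βH-octal-6-ene-9α-carboxylate
Conditions: 48% aq. HF, MeCN, 0 °C → rt
Reagents that add atoms: none
Why: Acidic fluoride cleaves both silyl ethers and avoids the base-induced β-elimination that the β-silyloxy ester could undergo with basic fluoride.

Step 12
Reactants: 21 methyl 3β,8α-dihydroxy-4β,5β-dimethyl-10βH-octal-6-ene-9α-carboxylate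
Product: 22 methyl 3β-hydroxy-4β,5β-dimethyl-8-oxo-10βH-octal-6-ene-9-carboxylate (C9 epimers and enol form)
Conditions: activated MnO2 (excess), CH2Cl2, rt
Reagents that add atoms: none
Why: MnO2 oxidises only the allylic C8 alcohol and leaves the saturated C3 alcohol; the labile C9 centre of the β-keto ester is removed in the next step.

Step 13
Reactants: 22 methyl 3β-hydroxy-4β,5β-dimethyl-8-oxo-10βH-octal-6-ene-9-carboxylate
Product: 23 (3S,4R,5R,10R)-3β-hydroxy-4β,5β-dimethyl-10βH-octal-6-en-8-one
Conditions: LiCl, H2O, DMSO, 140 °C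
Reagents that add atoms: none
Why: Krapcho dealkoxycarbonylation: chloride demethylates the β-keto ester, the carboxylate loses CO2 and the enolate is protonated at C9; C10 is not enolisable (only C9 flanks the ketone, C5 is quaternary), so the cis fusion is kept.

Step 14
Reactants: 23 (3S,4R,5R,10R)-3β-hydroxy-4β,5β-dimethyl-10βH-octal-6-en-8-one
Product: 24 3β-hydroxy-7-iodo-4β,5β-dimethyl-10βH-octal-6-en-8-one
Conditions: I2, pyridine, CH2Cl2, rt
Reagents that add atoms: iodine, II
Why: α-Iodination of the enone by conjugate addition of pyridine at C6, iodination of the C7 enolate and loss of pyridine; 4,4-disubstituted cyclohex-2-enones, the substructure present here, are standard substrates.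

Step 15
Reactants: 24 3β-hydroxy-7-iodo-4β,5β-dimethyl-10βH-octal-6-en-8-one; 25 methyl 2-chloropropanoate (racemic)
Product: 26 methyl (2R)-2-[(3S,4R,5R,10R)-3β-hydroxy-4β,5β-dimethyl-8-oxo-10βH-octal-6-en-7-yl]propanoate
Conditions: NiBr2·diglyme (10 mol%), one antipode of 4,4′-di(heptan-4-yl)-4,4′,5,5′-tetrahydro-2,2′-bioxazole (12 mol%), Mn powder (3 equiv), NaI (0.5 equiv), DMA, 0 °C → rt
Reagents that add atoms: none
Why: Proposed new method: zerovalent nickel bearing the chiral bis(oxazoline) should insert into the C7–I bond, the alkenylnickel should capture the planar α-ester radical formed by halogen abstraction from either enantiomer of 25, and reductive elimination from the resulting trivalent nickel species should form C7–C11 with C11 set by the ligand (11R), while Mn returns the catalyst to the zerovalent state; the closest known reaction type is the nickel-catalysed enantioconvergent reductive cross-coupling of α-chloro esters with aryl iodides and of alkenyl bromides with benzylic chlorides, which has not been shown with an α-iodoenone.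

Step 16
Reactants: 26 methyl (2R)-2-[(3S,4R,5R,10R)-3β-hydroxy-4β,5β-dimethyl-8-oxo-10βH-octal-6-en-7-yl]propanoate; 27 angelic acid [(2Z)-2-methylbut-2-enoic acid]
Product: 29 CNP0323033.1, methyl (11R)-3β-angeloyloxy-8-oxo-10βH-eremophil-6-en-12-oate, (3S,4R,5R,10R,11R), via mixed anhydride 28 (not isolated)
Conditions: 27, 2,4,6-trichlorobenzoyl chloride, Et3N, PhMe, rt; then 26, 75 °C
Reagents that add atoms: none
Why: Yamaguchi esterification; the mixed anhydride acylates the hindered C3 alcohol on heating without the Z to E isomerisation of the angelate that stronger activation causes, and triethylamine is too weak a base to epimerise C11.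

**Compound list**

1 | pent-4-enal | C=CCCC=O | starting material
2 | methyl bis(2,2,2-trifluoroethyl)phosphonoacetate | COC(=O)CP(=O)(OCC(F)(F)F)OCC(F)(F)F | starting material
3 | methyl (2Z)-hepta-2,6-dienoate | COC(=O)/C=C\CCC=C | intermediate
4 | methyl (2Z)-5-(1,2,4-trioxolan-3-yl)pent-2-enoate (secondary ozonide) | COC(=O)/C=C\CCC1OCOO1 | intermediate (not isolated)
5 | methyl (2Z)-6-oxohex-2-enoate | COC(=O)/C=C\CCC=O | intermediate
6 | (E)-2-bromobut-2-ene (methyl groups cis) | C/C=C(\C)Br | starting material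
7 | 2-(chloromethyl)-4,4,5,5-tetramethyl-1,3,2-dioxaborolane | ClCB1OC(C)(C)C(C)(C)O1 | starting material
8 | (Z)-but-2-en-2-yllithium (methyl groups cis) | C/C=C(\C)[Li] | intermediate (not isolated)
9 | lithium (Z)-but-2-en-2-yl(chloromethyl)(pinacolato)borate | [Li+].C/C=C(\C)[B-]1(CCl)OC(C)(C)C(C)(C)O1 | intermediate (not isolated)
10 | 4,4,5,5-tetramethyl-2-[(2E)-2-methylbut-2-en-1-yl]-1,3,2-dioxaborolane | C/C=C(\C)CB1OC(C)(C)C(C)(C)O1 | intermediate
11 | pinacol borate ester of 12 | COC(=O)/C=C\CC[C@H](OB1OC(C)(C)C(C)(C)O1)[C@H](C)C(C)=C | intermediate (not isolated)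
12 | methyl (2Z,6S,7R)-6-hydroxy-7,8-dimethylnona-2,8-dienoate | COC(=O)/C=C\CC[C@H](O)[C@H](C)C(C)=C | intermediate
13 | methyl (2Z,6S,7R)-6-[(tert-butyldimethylsilyl)oxy]-7,8-dimethylnona-2,8-dienoate | COC(=O)/C=C\CC[C@H](O[Si](C)(C)C(C)(C)C)[C@H](C)C(C)=C | intermediate
14 | 9-alkyl-9-borabicyclo[3.3.1]nonane from 13 (boron on C9, C8 epimers) | COC(=O)/C=C\CC[C@H](O[Si](C)(C)C(C)(C)C)[C@H](C)C(C)CB1C2CCCC1CCC2 | intermediate (not isolated)
15 | methyl (2Z,6S,7R)-6-[(tert-butyldimethylsilyl)oxy]-9-hydroxy-7,8-dimethylnon-2-enoate (C8 epimers) | COC(=O)/C=C\CC[C@H](O[Si](C)(C)C(C)(C)C)[C@H](C)C(C)CO | intermediate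
16 | methyl (2Z,6S,7R)-6-[(tert-butyldimethylsilyl)oxy]-7,8-dimethyl-9-oxonon-2-enoate (C8 epimers) | COC(=O)/C=C\CC[C@H](O[Si](C)(C)C(C)(C)C)[C@H](C)C(C)C=O | intermediate
17 | (triphenylphosphoranylidene)acetaldehyde | O=CC=P(c1ccccc1)(c1ccccc1)c1ccccc1 | starting material
18 | methyl (2Z,6S,7R,9E)-6-[(tert-butyldimethylsilyl)oxy]-7,8-dimethyl-11-oxoundeca-2,9-dienoate (C8 epimers) | COC(=O)/C=C\CC[C@H](O[Si](C)(C)C(C)(C)C)[C@H](C)C(C)/C=C/C=O | intermediate
19 | methyl (2Z,6S,7R,8E,10E)-6-[(tert-butyldimethylsilyl)oxy]-7,8-dimethyl-11-[(triisopropylsilyl)oxy]undeca-2,8,10-trienoate | COC(=O)/C=C\CC[C@H](O[Si](C)(C)C(C)(C)C)[C@H](C)/C(C)=C/C=C/O[Si](C(C)C)(C(C)C)C(C)C | intermediate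
20 | methyl 3β-[(tert-butyldimethylsilyl)oxy]-4β,5β-dimethyl-8α-[(triisopropylsilyl)oxy]-10βH-octal-6-ene-9α-carboxylate | CC(C)(C)[Si](C)(C)O[C@H]1CC[C@@H]2[C@H](C(=O)OC)[C@H](O[Si](C(C)C)(C(C)C)C(C)C)C=C[C@]2(C)[C@H]1C | intermediate
21 | methyl 3β,8α-dihydroxy-4β,5β-dimethyl-10βH-octal-6-ene-9α-carboxylate | O[C@H]1CC[C@@H]2[C@H](C(=O)OC)[C@H](O)C=C[C@]2(C)[C@H]1C | intermediate
22 | methyl 3β-hydroxy-4β,5β-dimethyl-8-oxo-10βH-octal-6-ene-9-carboxylate (C9 epimers) | O[C@H]1CC[C@@H]2C(C(=O)OC)C(=O)C=C[C@]2(C)[C@H]1C | intermediate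
23 | (3S,4R,5R,10R)-3β-hydroxy-4β,5β-dimethyl-10βH-octal-6-en-8-one | O[C@H]1CC[C@@H]2CC(=O)C=C[C@]2(C)[C@H]1C | intermediate
24 | 3β-hydroxy-7-iodo-4β,5β-dimethyl-10βH-octal-6-en-8-one | O[C@H]1CC[C@@H]2CC(=O)C(I)=C[C@]2(C)[C@H]1C | intermediate
25 | methyl 2-chloropropanoate (racemic) | CC(Cl)C(=O)OC | starting material
26 | methyl (2R)-2-[(3S,4R,5R,10R)-3β-hydroxy-4β,5β-dimethyl-8-oxo-10βH-octal-6-en-7-yl]propanoate | O[C@H]1CC[C@@H]2CC(=O)C([C@@H](C)C(=O)OC)=C[C@]2(C)[C@H]1C | intermediate
27 | angelic acid, (2Z)-2-methylbut-2-enoic acid | C/C=C(/C)C(=O)O | starting material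
28 | (2Z)-2-methylbut-2-enoic 2,4,6-trichlorobenzoic anhydride | C/C=C(/C)C(=O)OC(=O)c1c(Cl)cc(Cl)cc1Cl | intermediate (not isolated)
29 | CNP0323033.1, methyl (11R)-3β-angeloyloxy-8-oxo-10βH-eremophil-6-en-12-oate, (3S,4R,5R,10R,11R) | C/C=C(/C)C(=O)O[C@H]1CC[C@@H]2CC(=O)C([C@@H](C)C(=O)OC)=C[C@]2(C)[C@H]1C | target

**Step count**

Total: 16 steps. Longest linear sequence: 15 steps (steps 1, 2 and 4–16 from pent-4-enal); step 3 is a one-step side branch.

**Steps most likely to fail**

1. Step 15 (proposed new method). Reduction of the C7–I bond to C7–H or homocoupling of the iodoenone may outrun radical capture, and with a small methyl ester the ligand may control C11 only partly, giving both C11 epimers. The fallback uses known chemistry and sets out from 24. Negishi coupling with the Reformatsky reagent made from (4R)-4-benzyl-3-(bromoacetyl)-1,3-oxazolidin-2-one and Zn (Pd(dba)2, P(t-Bu)3, THF, rt, excess reagent because of the free hydroxyl) should give (4R)-4-benzyl-3-[(3β-hydroxy-4β,5β-dimethyl-8-oxo-10βH-octal-6-en-7-yl)acetyl]-1,3-oxazolidin-2-one F1. Auxiliary-controlled enolate methylation (NaN(SiMe3)2, 2.1 equiv, the first equivalent taken up by the C3 hydroxyl, then MeI, THF, −78 °C) should give (4R)-4-benzyl-3-[(2R)-2-(3β-hydroxy-4β,5β-dimethyl-8-oxo-10βH-octal-6-en-7-yl)propanoyl]-1,3-oxazolidin-2-one F2. The imide α-hydrogens, also allylic, are far more acidic than C9–H, and the Z-enolate is methylated on the face away from the benzyl group, which for the (R)-auxiliary gives 11R. Methanolysis with MeOMgBr (MeOH/THF, 0 °C) releases the auxiliary and comes back to the route at 26.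

2. Step 10. The diene must reach an s-cis conformer with the C5 methyl inside, so cyclisation may be slow enough for a 1,5-hydrogen shift of the dienol ether or Z/E drift of the enoate to compete. Endo and facial preferences may also be only partial, giving trans-fused or C5/C10-epimeric decalins. The fallback moves the activation from the diene to the dienophile and sets out from 18. Ac2O, Et3N and DMAP (60 °C) should give the Lewis-acid-stable dienyl acetate methyl (2Z,6S,7R,8E,10E)-11-acetoxy-6-[(tert-butyldimethylsilyl)oxy]-7,8-dimethylundeca-2,8,10-trienoate F3. Me2AlCl (CH2Cl2, −40 → 0 °C) complexes the ester, and the catalysed cycloaddition at low temperature, with stronger endo and facial bias, should give methyl 8α-acetoxy-3β-[(tert-butyldimethylsilyl)oxy]-4β,5β-dimethyl-10βH-octal-6-ene-9α-carboxylate F4. K2CO3 in MeOH at 0 °C removes the acetate to give methyl 3β-[(tert-butyldimethylsilyl)oxy]-8α-hydroxy-4β,5β-dimethyl-10βH-octal-6-ene-9α-carboxylate F5, and aq. HF in MeCN comes back to the route at 21.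

3. Step 4. Uncatalysed addition to the unhindered aldehyde, or a poorer fit of the β-methyl-substituted boronate in the acid-bound transition state, may lower the enantiofacial control and let some syn isomer form. The fallback takes the absolute configuration from the chiral pool and sets out from 5. The allenylzinc reagent formed from (S)-but-3-yn-2-yl methanesulfonate (Pd(OAc)2, PPh3, Et2Zn, THF, −78 → −20 °C) arises with inversion and adds through a cyclic SE2′ transition state, which should give the anti alcohol methyl (2Z,6S,7R)-6-hydroxy-7-methylnon-2-en-8-ynoate F6. TBSOTf and 2,6-lutidine give methyl (2Z,6S,7R)-6-[(tert-butyldimethylsilyl)oxy]-7-methylnon-2-en-8-ynoate F7. Markovnikov hydration (Ph3PAuNTf2, MeOH/H2O, rt) gives the methyl ketone methyl (2Z,6S,7S)-6-[(tert-butyldimethylsilyl)oxy]-7-methyl-8-oxonon-2-enoate F8. Non-basic methylenation (Zn, CH2Br2, TiCl4, THF/CH2Cl2, 0 °C) comes back to the route at 13.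

Further compounds
F1 | step 15 | (4R)-4-benzyl-3-[(3β-hydroxy-4β,5β-dimethyl-8-oxo-10βH-octal-6-en-7-yl)acetyl]-1,3-oxazolidin-2-one | O[C@H]1CC[C@@H]2CC(=O)C(CC(=O)N3C(=O)OC[C@H]3Cc4ccccc4)=C[C@]2(C)[C@H]1C
F2 | step 15 | (4R)-4-benzyl-3-[(2R)-2-(3β-hydroxy-4β,5β-dimethyl-8-oxo-10βH-octal-6-en-7-yl)propanoyl]-1,3-oxazolidin-2-one | O[C@H]1CC[C@@H]2CC(=O)C([C@@H](C)C(=O)N3C(=O)OC[C@H]3Cc4ccccc4)=C[C@]2(C)[C@H]1C
F3 | step 10 | methyl (2Z,6S,7R,8E,10E)-11-acetoxy-6-[(tert-butyldimethylsilyl)oxy]-7,8-dimethylundeca-2,8,10-trienoate | COC(=O)/C=C\CC[C@H](O[Si](C)(C)C(C)(C)C)[C@H](C)/C(C)=C/C=C/OC(C)=O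
F4 | step 10 | methyl 8α-acetoxy-3β-[(tert-butyldimethylsilyl)oxy]-4β,5β-dimethyl-10βH-octal-6-ene-9α-carboxylate | CC(C)(C)[Si](C)(C)O[C@H]1CC[C@@H]2[C@H](C(=O)OC)[C@H](OC(C)=O)C=C[C@]2(C)[C@H]1C
F5 | step 10 | methyl 3β-[(tert-butyldimethylsilyl)oxy]-8α-hydroxy-4β,5β-dimethyl-10βH-octal-6-ene-9α-carboxylate | CC(C)(C)[Si](C)(C)O[C@H]1CC[C@@H]2[C@H](C(=O)OC)[C@H](O)C=C[C@]2(C)[C@H]1C
F6 | step 4 | methyl (2Z,6S,7R)-6-hydroxy-7-methylnon-2-en-8-ynoate | COC(=O)/C=C\CC[C@H](O)[C@H](C)C#C
F7 | step 4 | methyl (2Z,6S,7R)-6-[(tert-butyldimethylsilyl)oxy]-7-methylnon-2-en-8-ynoate | COC(=O)/C=C\CC[C@H](O[Si](C)(C)C(C)(C)C)[C@H](C)C#C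
F8 | step 4 | methyl (2Z,6S,7S)-6-[(tert-butyldimethylsilyl)oxy]-7-methyl-8-oxonon-2-enoate | COC(=O)/C=C\CC[C@H](O[Si](C)(C)C(C)(C)C)[C@H](C)C(C)=O
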